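**Remark (convention and assumption):** Labdane numbering of the target is used for all intermediates (C17 on C8, C18/C19 on C4, C20 on C10, side chain C11–C16). β means the face carrying the C10 methyl (C20), α the opposite face. The target is taken exactly as drawn, (3R,5S,8S,9S,10R), so that its C5 maps onto C5 of (S)-carvone.

## Retrosynthetic overview

1. The side chain C13=C14–C15 comes from a terminal alkyne (carboalumination/CH2O). The 3β-Br comes from a C2=C3 bromoalkene (radical hydrogenation), itself from a C3 ketone. The 8α-OH comes from the Δ7 alkene (epoxide/hydride). The C9–C11 bond comes from an anti-SN2′ substitution at a C7 picolinate, after Wharton transposition of the C9 enone.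
2. Key disconnection: the C3–C4 bond of ring A, opened to a tertiary C4 radical (H• added to an isopropenyl group on C5) and a nitrile carbon C3 on the tether C10–C1–C2. The precursor is a monocyclic, twice α′-alkylated carvone.
3. Enabling feature: ring B (C5–C10) with C17 on C8 and C4 on C5 is a p-menthane whose oxygenated carbon (C9) lies next to the methyl-bearing C8, i.e. (S)-carvone. The quaternary gem-dimethyl C4 flanked by the heteroatom-bearing C3 is the retron of Markovnikov H-atom transfer to that isopropenyl group followed by radical ring closure.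
4. Ring order: ring B is the carvone ring (bought, never opened). Ring A (C10, C1, C2, C3, C4, C5) is closed last, in step 3. The trans ring fusion is fixed before closure by C5 (chiral pool) and the anti alkylation at C10.

Key step: step 3

## Route

Step 1
Reactants: 1 (S)-(+)-carvone
Product: 3 trans-6-methylcarvone, via lithium dienolate 2 (not isolated)
Conditions: LDA, THF, −78 °C; MeI, −78 to 0 °C
Reagents that add atoms: iodomethane, CI
Why: Kinetic α′-deprotonation of the enone and SN2 methylation of the cross-conjugated lithium dienolate is the standard C6 alkylation of carvone, the methyl entering mainly anti to the isopropenyl group, and the epimer composition at this carbon (the later C10) is irrelevant because it is enolised again in step 2.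

Step 2
Reactants: 3 trans-6-methylcarvone; 4 acrylonitrile
Product: 6 cyanoethyl ketone 6-(2-cyanoethyl)-6-methylcarvone [cyanoethyl anti to isopropenyl], via lithium dienolate 5 (not isolated)
Conditions: LDA, THF, −78 °C; 4, −78 to −30 °C; AcOH quench
Reagents that add atoms: none
Why: Michael addition (cyanoethylation) of the tetrasubstituted kinetic α′-enolate should take place on the enolate face anti to the vicinal isopropenyl group, which sets the quaternary C10 with the C1–C2–C3 chain trans to C4 and the methyl C20 cis to it, the relationship that makes the later ring fusion trans.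

Step 3
Reactants: 6 cyanoethyl ketone
Product: 8 enedione 4,4,8,10-tetramethyl-5αH-10β-decal-7-ene-3,9-dione, via ketimine 7 (not isolated)
Conditions: Fe(acac)3 (cat.), PhSiH3, EtOH (0.02 M), 60 °C; then 1 M HCl, THF, rt
Reagents that add atoms: water, O
Why: An iron hydride formed from Fe(acac)3, PhSiH3 and EtOH transfers H• to the CH2 terminus of the isopropenyl group (Markovnikov), which turns that carbon into the second methyl on C4 and leaves a tertiary C4 radical that adds to the nitrile carbon C3; the iminyl radical is reduced to ketimine 7, which is hydrolysed to the C3 ketone on acidic work-up. The closest known reaction type is the metal-hydride HAT-initiated (Mukaiyama-type) reductive radical cyclization of alkenyl nitriles to α-quaternary cycloalkanones. Ring A is closed by C3–C4 bond formation in a 6-exo-dig radical addition, so that a tertiary alkene carbon and a nitrile carbon, both electrophilic in polar terms, are joined. No new stereocentre is created in this step (C4 carries two methyls, C3 becomes a carbonyl), and the trans ring fusion follows from C5 (from carvone) and C10 (step 2), whose radical-bearing and nitrile-bearing substituents are trans-diequatorial on ring B and can only close to the trans-fused bicycle. The step needs chemoselective H-atom transfer to the electron-rich 1,1-disubstituted alkene in the presence of the enone, and ring closure faster than reduction of the radical or intermolecular addition to the enone. The substrate secures this through the poor H-atom acceptor character of the conjugated enone, the preorganised trans-diequatorial tether with fully substituted carbons at both ends, and high dilution.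

Step 4
Reactants: 8 enedione
Product: 10 enol triflate 9-oxo-4,4,8,10-tetramethyl-5αH-10β-decala-2,7-dien-3-yl triflate, via potassium enolate 9 (not isolated)
Conditions: KHMDS, THF, −78 °C; PhNTf2, −78 to 0 °C
Reagents that add atoms: N-phenylbis(trifluoromethanesulfonimide), O=S(=O)(N(c1ccccc1)S(=O)(=O)C(F)(F)F)C(F)(F)F
Why: Kinetic deprotonation should occur only at C2, the single α-CH2 of the saturated C3 ketone (C4 is quaternary and the enone has no α′-hydrogen), and O-sulfonylation of this enolate gives the Δ2 enol triflate as is usual for 4,4-dimethyl-3-ketones.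

Step 5
Reactants: 10 enol triflate
Product: 11 bromodienone 3-bromo-4,4,8,10-tetramethyl-5αH-10β-decala-2,7-dien-9-one
Conditions: Ni(OAc)2·4H2O (cat.), cod, Zn (cat.), LiBr, DMA/THF, rt
Reagents that add atoms: lithium bromide, [Li+].[Br-]
Why: Nickel-catalysed triflate-to-halide exchange (oxidative addition of Ni(0), triflate/bromide metathesis, reductive elimination) should convert the enol triflate into the alkenyl bromide without touching the enone, and this bromoalkene carries the future C3–Br bond at a protected oxidation level through the next six steps.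

Step 6
Reactants: 11 bromodienone
Product: 12 epoxy ketone 3-bromo-7α,8α-epoxy-4,4,8,10-tetramethyl-5αH-10β-decal-2-en-9-one
Conditions: 30% H2O2, NaOH (cat.), MeOH, 0 °C
Reagents that add atoms: hydrogen peroxide, OO
Why: Weitz–Scheffer nucleophilic epoxidation of the enone, in which hydroperoxide adds axially to C7 on the α face (trans to the C5–C4 bond, as with carvone itself), should give the 7α,8α-epoxide while the electron-poor bromoalkene stays inert.

Step 7
Reactants: 12 epoxy ketone
Product: 14 allylic alcohol 3-bromo-4,4,8,10-tetramethyl-5αH-10β-decala-2,8-dien-7α-ol, via epoxy hydrazone 13 (not isolated)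
Conditions: N2H4·H2O, AcOH (cat.), MeOH, 0 °C to rt
Reagents that add atoms: none
Why: Wharton transposition, in which the epoxy hydrazone collapses with loss of N2, moves the oxygen function from C9 to C7 with retention of the C7–O configuration (7α) and places the alkene at C8=C9, ready for substitution at C9.

Step 8
Reactants: 14 allylic alcohol
Product: 15 7α-picolinate of 14
Conditions: picolinic acid, DCC, DMAP (cat.), CH2Cl2, rt
Reagents that add atoms: picolinic acid, OC(=O)c1ccccn1
Why: Steglich esterification installs the picolinate, a chelating leaving group that makes copper-mediated allylic substitution γ-selective and anti-stereospecific.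

Step 9
Reactants: 15 7α-picolinate; 16 (4-bromobut-1-yn-1-yl)trimethylsilane
Product: 18 silylalkyne 3-bromo-9β-[4-(trimethylsilyl)but-3-yn-1-yl]-4,4,8,10-tetramethyl-5αH-9αH-10β-decala-2,7-diene, via Grignard reagent 17 (not isolated)
Conditions: 16, Mg, THF, rt; then CuBr·SMe2, 15, THF, −40 to 0 °C
Reagents that add atoms: none
Why: Copper-mediated anti-SN2′ substitution of the allylic picolinate by the alkyl Grignard reagent should deliver the C11–C14 chain to C9 on the face opposite to the 7α leaving group, i.e. 9β (cis to C20, H9 α), with the alkene moving to C7=C8, while the alkenyl bromide is inert to the alkylcopper species at low temperature.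

Step 10
Reactants: 18 silylalkyne
Product: 19 7α,8α-epoxide of 18
Conditions: mCPBA, NaHCO3, CH2Cl2, 0 °C
Reagents that add atoms: meta-chloroperoxybenzoic acid, OOC(=O)c1cccc(Cl)c1
Why: Prilezhaev epoxidation should occur only at the electron-rich trisubstituted Δ7 alkene and from the α face, because the β face is shielded by the axial C10 methyl and the 9β side chain, while the bromoalkene and the silylalkyne do not react.

Step 11
Reactants: 19 epoxide
Product: 20 tertiary alcohol 3-bromo-9β-[4-(trimethylsilyl)but-3-yn-1-yl]-4,4,8β,10β-tetramethyl-5αH-9αH-decal-2-en-8α-ol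
Conditions: LiAlH4, THF, 0 to 50 °C
Reagents that add atoms: none
Why: Hydride opens the trisubstituted epoxide by SN2 attack at the less substituted C7, so the oxygen stays on C8 with its configuration and the tertiary 8α-alcohol with C17 β results, while alkenyl bromide and silylalkyne are inert to LiAlH4.

Step 12
Reactants: 20 tertiary alcohol
Product: 21 bromide 3β-bromo-9β-[4-(trimethylsilyl)but-3-yn-1-yl]-4,4,8β,10β-tetramethyl-5αH-9αH-decalin-8α-ol
Conditions: Mn(dpm)3 (cat.), PhSiH3, TBHP, i-PrOH, rt
Reagents that add atoms: none
Why: Manganese-hydride HAT hydrogenation, a method that reduces haloalkenes to alkyl halides without C–halogen cleavage and under thermodynamic stereocontrol, should add H• to C2 and then deliver the second hydrogen to the α-bromo C3 radical axially from the α face (anti to the axial 4β-methyl), giving the equatorial 3β-bromide, with no other alkene present and the silylalkyne a poor H-atom acceptor.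

Step 13
Reactants: 21 bromide
Product: 22 terminal alkyne 3β-bromo-9β-(but-3-yn-1-yl)-4,4,8β,10β-tetramethyl-5αH-9αH-decalin-8α-ol
Conditions: K2CO3, MeOH, rt
Reagents that add atoms: none
Why: Base-mediated methanolysis of the alkynyl–silicon bond frees the terminal alkyne under conditions that cannot affect the equatorial neopentyl-type secondary bromide (no antiperiplanar hydrogen for E2, no access for SN2).

Step 14
Reactants: 22 terminal alkyne
Product: 24 target (E)-3β-bromo-labd-13-ene-8α,15-diol, via alkenylalane 23 (not isolated)
Conditions: Me3Al, Cp2ZrCl2 (cat.), CH2Cl2, 0 °C to rt; then (CH2O)n, THF, 0 °C to rt; aq. Rochelle salt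
Reagents that add atoms: trimethylaluminium, C[Al](C)C; formaldehyde (from paraformaldehyde), C=O
Why: Negishi zirconium-catalysed carboalumination adds methyl and aluminium syn across the terminal alkyne (methyl to C13, aluminium to C14), and trapping of the alkenylalane with formaldehyde with retention should give the (E)-trisubstituted allylic alcohol, the tertiary alcohol being carried as its aluminium alkoxide.

## Compound list

1 | (S)-(+)-carvone, (5S)-2-methyl-5-(prop-1-en-2-yl)cyclohex-2-en-1-one | C=C(C)[C@H]1CC=C(C)C(=O)C1 | starting material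
2 | lithium α′-dienolate of carvone | C=C(C)[C@H]1CC=C(C)C(O[Li])=C1 | intermediate (not isolated)
3 | trans-6-methylcarvone, (5S,6R)-2,6-dimethyl-5-(prop-1-en-2-yl)cyclohex-2-en-1-one (minor 6-epimer carried along) | C=C(C)[C@H]1CC=C(C)C(=O)[C@@H]1C | intermediate
4 | acrylonitrile | C=CC#N | starting material
5 | lithium α′-dienolate of 6-methylcarvone | C=C(C)[C@H]1CC=C(C)C(O[Li])=C1C | intermediate (not isolated)
6 | 3-[(1R,6R)-1,3-dimethyl-2-oxo-6-(prop-1-en-2-yl)cyclohex-3-en-1-yl]propanenitrile (cyanoethyl trans, methyl cis to isopropenyl) | C=C(C)[C@H]1CC=C(C)C(=O)[C@]1(C)CCC#N | intermediate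
7 | N–H ketimine at C3 of the trans-fused bicycle (3-imino-4,4,8,10-tetramethyl-5αH,10β-decal-7-en-9-one) | O=C1C(C)=CC[C@@H]2C(C)(C)C(=N)CC[C@@]12C | intermediate (not isolated)
8 | 4,4,8,10-tetramethyl-5αH,10β-decal-7-ene-3,9-dione (trans-fused) | O=C1C(C)=CC[C@@H]2C(C)(C)C(=O)CC[C@@]12C | intermediate
9 | potassium Δ2-enolate of 8 (C3–OK) | O=C1C(C)=CC[C@@H]2C(C)(C)C(O[K])=CC[C@@]12C | intermediate (not isolated)
10 | 9-oxo-4,4,8,10-tetramethyl-5αH,10β-decala-2,7-dien-3-yl trifluoromethanesulfonate | O=C1C(C)=CC[C@@H]2C(C)(C)C(OS(=O)(=O)C(F)(F)F)=CC[C@@]12C | intermediate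
11 | 3-bromo-4,4,8,10-tetramethyl-5αH,10β-decala-2,7-dien-9-one | O=C1C(C)=CC[C@@H]2C(C)(C)C(Br)=CC[C@@]12C | intermediate
12 | 3-bromo-7α,8α-epoxy-4,4,8,10-tetramethyl-5αH,10β-decal-2-en-9-one | O=C1[C@@]2(C)O[C@H]2C[C@@H]3C(C)(C)C(Br)=CC[C@@]13C | intermediate
13 | hydrazone of 12 at C9 | NN=C1[C@@]2(C)O[C@H]2C[C@@H]3C(C)(C)C(Br)=CC[C@@]13C | intermediate (not isolated)
14 | 3-bromo-4,4,8,10-tetramethyl-5αH,10β-decala-2,8-dien-7α-ol | C1=C(C)[C@@H](O)C[C@@H]2C(C)(C)C(Br)=CC[C@@]12C | intermediate
15 | 7α-picolinate (pyridine-2-carboxylate) of 14 | C1=C(C)[C@@H](OC(=O)c3ccccn3)C[C@@H]2C(C)(C)C(Br)=CC[C@@]12C | intermediate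
16 | (4-bromobut-1-yn-1-yl)trimethylsilane | C[Si](C)(C)C#CCCBr | starting material
17 | [4-(trimethylsilyl)but-3-yn-1-yl]magnesium bromide | C[Si](C)(C)C#CCC[Mg]Br | intermediate (not isolated)
18 | 3-bromo-9β-[4-(trimethylsilyl)but-3-yn-1-yl]-4,4,8,10-tetramethyl-5αH,9αH,10β-decala-2,7-diene | C[Si](C)(C)C#CCC[C@@H]1C(C)=CC[C@@H]2C(C)(C)C(Br)=CC[C@@]12C | intermediate
19 | 7α,8α-epoxide of 18 | C[Si](C)(C)C#CCC[C@@H]1[C@@]3(C)O[C@H]3C[C@@H]2C(C)(C)C(Br)=CC[C@@]12C | intermediate
20 | 3-bromo-9β-[4-(trimethylsilyl)but-3-yn-1-yl]-4,4,8β,10β-tetramethyl-5αH,9αH-decal-2-en-8α-ol | C[Si](C)(C)C#CCC[C@@H]1[C@@](C)(O)CC[C@@H]2C(C)(C)C(Br)=CC[C@@]12C | intermediate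
21 | 3β-bromo-9β-[4-(trimethylsilyl)but-3-yn-1-yl]-4,4,8β,10β-tetramethyl-5αH,9αH-decalin-8α-ol | C[Si](C)(C)C#CCC[C@@H]1[C@@](C)(O)CC[C@@H]2C(C)(C)[C@H](Br)CC[C@@]12C | intermediate
22 | 3β-bromo-9β-(but-3-yn-1-yl)-4,4,8β,10β-tetramethyl-5αH,9αH-decalin-8α-ol | C#CCC[C@@H]1[C@@](C)(O)CC[C@@H]2C(C)(C)[C@H](Br)CC[C@@]12C | intermediate
23 | (E)-alkenyl(dimethyl)alane from 22 (Al on C14, new methyl on C13, C8–O as dimethylaluminium alkoxide) | C[Al](C)/C=C(\C)CC[C@@H]1[C@@](C)(O[Al](C)C)CC[C@@H]2C(C)(C)[C@H](Br)CC[C@@]12C | intermediate (not isolated)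
24 | (E)-5-[(1S,2S,4aS,6R,8aR)-6-bromo-2-hydroxy-2,5,5,8a-tetramethyldecahydronaphthalen-1-yl]-3-methylpent-2-en-1-ol | C/C(=C\CO)CC[C@H]1[C@]2(C)CC[C@@H](Br)C(C)(C)[C@H]2CC[C@]1(C)O | target

## Step count and risk

Total step count: 14. Longest linear sequence: 14 steps (from 1; 4 and 16 are bought).

**Step 3 (key step).** The 6-exo-dig addition of the tertiary C4 radical to the nitrile may be too slow, so that plain reduction of the radical (net hydrogenation of the isopropenyl group) or intermolecular addition to the enone of a second molecule takes over. The fallback replaces the nitrile by the faster carbonyl acceptor and builds the tether in another way. It sets out from 3: alkylation of the α′-enolate (LDA, allyl bromide) should give 6-allyl-6-methylcarvone F1 with the allyl group anti to isopropenyl. Nitrite-modified, aldehyde-selective Wacker oxidation of the monosubstituted alkene (PdCl2(PhCN)2, CuCl2, AgNO2, t-BuOH/MeNO2, O2) should give the aldehyde F2. Iron-hydride HAT cyclization onto the aldehyde (Fe(acac)3, PhSiH3, EtOH/ethylene glycol, 60 °C) should give the 3-hydroxy enone F3 as a C3 epimer mixture. Dess–Martin oxidation brings the route back at 8.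

**Step 9.** Regiocontrol may be lost: the alkylcopper has to attack C9 next to the quaternary C10 and on the face of its methyl group, so direct SN2 substitution at C7 or reduction of the allylic ester may compete. The fallback delivers the carbon intramolecularly by a [3,3] shift. It sets out from 14: MnO2 oxidation should give the transposed enone F4. Luche reduction with axial hydride delivery should give the 7β-alcohol F5. Johnson–Claisen rearrangement (MeC(OEt)3, cat. propionic acid, 140 °C) should transfer the acetate unit suprafacially to the β face of C9 and give the ester F6 with the Δ7 alkene. LiAlH4 reduction gives the primary alcohol F7, and I2/PPh3/imidazole gives the iodide F8. Displacement with lithium (trimethylsilyl)acetylide in THF/DMPU comes back to the route at 18.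

**Step 12.** H-atom transfer to the hindered bromoalkene may be slow, so that reduction of the silylalkyne or loss of bromine by over-reduction competes. The fallback moves the hydrogenation to a stage where the bromoalkene is the only C=C bond and carries the saturated bromide onward. It sets out from 12: the same manganese-hydride hydrogenation should give the 3β-bromo epoxy ketone F9. Wharton transposition gives the allylic alcohol F10, and esterification gives the picolinate F11. Anti-SN2′ substitution with 17 gives the silylalkyne F12, and mCPBA gives the epoxide F13. Hydride opening with LiAlH4 at 0 °C, which the equatorial neopentyl-type bromide should survive, comes back to the route at 21.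

## Further compounds

F1 | step 3 | 6-allyl-6-methylcarvone (allyl trans, methyl cis to isopropenyl) | C=C(C)[C@H]1CC=C(C)C(=O)[C@]1(C)CC=C
F2 | step 3 | 3-[(1R,6R)-1,3-dimethyl-2-oxo-6-(prop-1-en-2-yl)cyclohex-3-en-1-yl]propanal | C=C(C)[C@H]1CC=C(C)C(=O)[C@]1(C)CCC=O
F3 | step 3 | 3-hydroxy-4,4,8,10-tetramethyl-5αH,10β-decal-7-en-9-one (C3 epimers) | O=C1C(C)=CC[C@@H]2C(C)(C)C(O)CC[C@@]12C
F4 | step 9 | 3-bromo-4,4,8,10-tetramethyl-5αH,10β-decala-2,8-dien-7-one | C1=C(C)C(=O)C[C@@H]2C(C)(C)C(Br)=CC[C@@]12C
F5 | step 9 | 3-bromo-4,4,8,10-tetramethyl-5αH,10β-decala-2,8-dien-7β-ol | C1=C(C)[C@H](O)C[C@@H]2C(C)(C)C(Br)=CC[C@@]12C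
F6 | step 9 | ethyl 2-(3-bromo-4,4,8,10-tetramethyl-5αH,9αH,10β-decala-2,7-dien-9β-yl)acetate | CCOC(=O)C[C@@H]1C(C)=CC[C@@H]2C(C)(C)C(Br)=CC[C@@]12C
F7 | step 9 | 2-(3-bromo-4,4,8,10-tetramethyl-5αH,9αH,10β-decala-2,7-dien-9β-yl)ethanol | OCC[C@@H]1C(C)=CC[C@@H]2C(C)(C)C(Br)=CC[C@@]12C
F8 | step 9 | 3-bromo-9β-(2-iodoethyl)-4,4,8,10-tetramethyl-5αH,9αH,10β-decala-2,7-diene | ICC[C@@H]1C(C)=CC[C@@H]2C(C)(C)C(Br)=CC[C@@]12C
F9 | step 12 | 3β-bromo-7α,8α-epoxy-4,4,8,10-tetramethyl-5αH,10β-decalin-9-one | O=C1[C@@]2(C)O[C@H]2C[C@@H]3C(C)(C)[C@H](Br)CC[C@@]13C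
F10 | step 12 | 3β-bromo-4,4,8,10-tetramethyl-5αH,10β-decal-8-en-7α-ol | C1=C(C)[C@@H](O)C[C@@H]2C(C)(C)[C@H](Br)CC[C@@]12C
F11 | step 12 | 7α-picolinate of F10 | C1=C(C)[C@@H](OC(=O)c3ccccn3)C[C@@H]2C(C)(C)[C@H](Br)CC[C@@]12C
F12 | step 12 | 3β-bromo-9β-[4-(trimethylsilyl)but-3-yn-1-yl]-4,4,8,10-tetramethyl-5αH,9αH,10β-decal-7-ene | C[Si](C)(C)C#CCC[C@@H]1C(C)=CC[C@@H]2C(C)(C)[C@H](Br)CC[C@@]12C
F13 | step 12 | 7α,8α-epoxide of F12 | C[Si](C)(C)C#CCC[C@@H]1[C@@]3(C)O[C@H]3C[C@@H]2C(C)(C)[C@H](Br)CC[C@@]12C
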